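**Assumptions:** (R)-5-oxotetrahydrofuran-2-carboxylic acid (from D-glutamic acid) is commercially available. The (E)-epoxygeranate from Step 5 is separated from its Z isomer by chromatography. The secondary alcohol needs no protection in Steps 7–11.

## Retrosynthetic overview
- The target comes from cross-metathesis of the ring diene **11** (ring–CH2CH2C(Me)=CH2) with the farnesyl-derived terminal alkene **13** (from farnesyl bromide and allylMgBr).
- Diene **11** comes from the cyclogeranyl-type iodide **9** by photochemical radical allylation.
- The only ring is formed by a Ti/Co photocatalytic radical 6-endo epoxide cyclization of (S)-6,7-epoxygeraniol **7**. This forms C4–C5, sets C5 relative to C3, and places the Δ1(10) alkene.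
- Epoxide **7** is made from (R)-5-oxotetrahydrofuran-2-carboxylic acid (**1**): Weinreb opening, MeMgBr, epoxide closure with inversion, HWE, DIBAL.
- The ring is formed first, and the side chain is attached afterwards.

## Route

**Step 1**
Reactants: **1** (R)-5-oxotetrahydrofuran-2-carboxylic acid
Product: **2** (2R)-2-hydroxy-5-[methoxy(methyl)amino]-5-oxopentanoic acid
Conditions: MeNH(OMe)·HCl (3 equiv), i-PrMgCl (6 equiv), THF, −20 → 0 °C
Reagents that add atoms: N,O-dimethylhydroxylamine, CNOC
Why: Williams-type Weinreb aminolysis opens the electrophilic lactone, while the acid is protected as its Mg carboxylate. The stereocenter is untouched.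

**Step 2**
Reactants: **2**
Product: **3** methyl (2R)-2-hydroxy-5-[methoxy(methyl)amino]-5-oxopentanoate
Conditions: TMSCHN2, MeOH/PhMe, 0 °C
Reagents that add atoms: trimethylsilyldiazomethane, C[Si](C)(C)C=[N+]=[N-]
Why: TMSCHN2 esterifies the carboxylic acid chemoselectively in the presence of the Weinreb amide and the free OH.

**Step 3**
Reactants: **3**
Product: **4** (5R)-5,6-dihydroxy-6-methylheptan-2-one
Conditions: MeMgBr (5 equiv), THF, −10 → 0 °C
Reagents that add atoms: methylmagnesium bromide, C[Mg]Br
Why: Grignard double addition turns the ester into the CMe2OH group, and the Weinreb amide stops at the methyl ketone through its stable chelate. The stereocenter is not involved.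

**Step 4**
Reactants: **4**
Product: **5** (S)-sulcatone epoxide, (5S)-5,6-epoxy-6-methylheptan-2-one
Conditions: TsCl, pyridine, DMAP, 0 °C; then K2CO3, MeOH, rt (one pot)
Reagents that add atoms: none
Why: Only the secondary OH is sulfonylated, and the tertiary alkoxide then closes by intramolecular Williamson (3-exo-tet). Inversion at the carbinol carbon converts the (R)-diol into the (S)-epoxide (3S series).

**Step 5**
Reactants: **5**
Product: **6** ethyl (2E,6S)-6,7-epoxy-3,7-dimethyloct-2-enoate
Conditions: (EtO)2P(O)CH2CO2Et, NaH, THF, 0 °C → rt; chromatographic removal of the Z isomer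
Reagents that add atoms: triethyl phosphonoacetate, CCOC(=O)CP(=O)(OCC)OCC
Why: Horner–Wadsworth–Emmons olefination of the methyl ketone gives mainly the E-enoate. The E geometry is needed so that the chain becomes equatorial in the later cyclization.

**Step 6**
Reactants: **6**
Product: **7** (2E,6S)-6,7-epoxygeraniol
Conditions: DIBAL-H (2.5 equiv), CH2Cl2, −78 °C
Reagents that add atoms: none
Why: DIBAL reduces the ester to the allylic alcohol and leaves the trisubstituted epoxide intact. The alcohol is needed because the enoate would make the alkene polarity-mismatched for the nucleophilic tertiary radical.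

**Step 7**
Reactants: **7**
Product: **8** (1S,5R)-5-(hydroxymethyl)-4,6,6-trimethylcyclohex-3-en-1-ol
Conditions: Cp2TiCl2 (10 mol %), Co(dmgH)2pyCl (5 mol %), 2,4,6-collidine (0.3 equiv), 3DPAFIPN (1 mol %), THF (0.02 M), blue LEDs (455 nm), 25 °C, 24 h
Reagents that add atoms: none (redox-neutral isomerization)
Why: Proposed new method: light-driven Ti(IV)/Ti(III) turnover gives Cp2TiCl, which opens the epoxide homolytically to the tertiary C4 radical and leaves a Ti–O on C3. The radical closes 6-endo through a chair transition state with the C3–O and the E-chain both equatorial, giving 3,5-cis (3S,5R) and setting C5 without any chiral catalyst. The tertiary C10 radical is then dehydrogenated by cobaloxime HAT/H-atom re-addition equilibration, which should funnel it to the more substituted endocyclic Δ1(10) alkene; the hindered C5–H blocks Δ5(10), which would destroy C5. The closest known reactions are Cp2TiCl radical epoxypolyene cyclization (exocyclic alkene by Ti β-H elimination) and Co-catalysed dehydrogenation or isomerization. The new feature is combining them catalytically and photochemically so that the endocyclic alkene forms in the same step.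

**Step 8**
Reactants: **8**
Product: **9** (1S,5R)-5-(iodomethyl)-4,6,6-trimethylcyclohex-3-en-1-ol
Conditions: PPh3, I2, imidazole, CH2Cl2, 0 °C
Reagents that add atoms: iodine, II
Why: Appel iodination is selective for the unhindered primary alcohol over the secondary alcohol flanked by the quaternary carbon. Both stereocenters are untouched.

**Step 9**
Reactants: **9**, **10** 2-methylallyl phenyl sulfone
Product: **11** (1S,5R)-4,6,6-trimethyl-5-(3-methylbut-3-en-1-yl)cyclohex-3-en-1-ol
Conditions: 4CzIPN (2 mol %), Et3N (3 equiv), MeCN, blue LEDs, rt
Reagents that add atoms: none beyond reactant **10**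
Why: Et3N-derived α-aminoalkyl radicals abstract iodine (XAT) to give the primary radical. The radical adds to the CH2= terminus of the sulfone, and β-scission of PhSO2• gives the 1,1-disubstituted alkene (Keck-type radical allylation). This forms the C–C bond between the ring CH2 and the chain.

**Step 10**
Reactants: **12** (E,E)-farnesyl bromide
Product: **13** (E,E)-farnesyl-allyl triene, CH2=CH–CH2–CH2–farnesyl-type chain (C18H30)
Conditions: CH2=CHCH2MgBr (1.5 equiv), Li2CuCl4 (5 mol %), THF, −20 °C → rt
Reagents that add atoms: allylmagnesium bromide, C=CC[Mg]Br
Why: Kochi-type Cu-catalysed SN2 coupling of a Grignard reagent with an allylic bromide retains the E geometry of both alkenes and makes the CH2CH2 tail-to-tail link.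

**Step 11**
Reactants: **11**, **13**
Product: **14** camelliol C
Conditions: Hoveyda–Grubbs II (5 mol %), 13 (2.5 equiv), CH2Cl2 (0.05 M), 40 °C, N2 sweep to remove ethylene; chromatography to remove the minor Z isomer
Reagents that add atoms: none
Why: Cross-metathesis of the 1,1-disubstituted alkene with the terminal alkene releases ethylene and gives the trisubstituted (E)-alkene under thermodynamic control. No stereocenter is touched.

## Compound list
1 | (R)-5-oxotetrahydrofuran-2-carboxylic acid | OC(=O)[C@H]1CCC(=O)O1 | starting material
2 | (2R)-2-hydroxy-5-[methoxy(methyl)amino]-5-oxopentanoic acid | OC(=O)[C@H](O)CCC(=O)N(C)OC | intermediate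
3 | methyl (2R)-2-hydroxy-5-[methoxy(methyl)amino]-5-oxopentanoate | COC(=O)[C@H](O)CCC(=O)N(C)OC | intermediate
4 | (5R)-5,6-dihydroxy-6-methylheptan-2-one | CC(C)(O)[C@H](O)CCC(C)=O | intermediate
5 | (S)-sulcatone epoxide | CC(=O)CC[C@@H]1OC1(C)C | intermediate
6 | ethyl (2E,6S)-epoxygeranate | CCOC(=O)/C=C(\C)CC[C@@H]1OC1(C)C | intermediate
7 | (2E,6S)-6,7-epoxygeraniol | OC/C=C(\C)CC[C@@H]1OC1(C)C | intermediate
8 | (1S,5R)-5-(hydroxymethyl)-4,6,6-trimethylcyclohex-3-en-1-ol | OC[C@@H]1C(C)=CC[C@H](O)C1(C)C | intermediate
9 | (1S,5R)-5-(iodomethyl)-4,6,6-trimethylcyclohex-3-en-1-ol | IC[C@@H]1C(C)=CC[C@H](O)C1(C)C | intermediate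
10 | 2-methylallyl phenyl sulfone | CC(=C)CS(=O)(=O)c1ccccc1 | starting material
11 | (1S,5R)-4,6,6-trimethyl-5-(3-methylbut-3-en-1-yl)cyclohex-3-en-1-ol | C=C(C)CC[C@@H]1C(C)=CC[C@H](O)C1(C)C | intermediate
12 | (E,E)-farnesyl bromide | BrC/C=C(\C)CC/C=C(\C)CCC=C(C)C | starting material
13 | (E,E)-farnesyl-allyl triene | C=CCC/C=C(\C)CC/C=C(\C)CCC=C(C)C | intermediate
14 | camelliol C | CC(C)=CCC/C(C)=C/CC/C(C)=C/CC/C=C(\C)CC[C@@H]1C(C)=CC[C@H](O)C1(C)C | target

**Atom check:** 11 (C14H24O) + 13 (C18H30) − C2H4 = C30H50O, which is camelliol C.

**Stereochemistry check:** The 3S center comes from (R)-1 through one inversion at the epoxide closure. C5 (R) is set cis to C3 by the chair radical cyclization. Neither center is touched in Steps 8–11.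

## Totals
Total steps: 11 (including the parallel preparation of **13**). Longest linear sequence: 10 steps, from **1** to camelliol C.

## Three steps most likely to fail
1. **Step 7 (proposed new step):** the Ti/Co photocatalytic cyclization may give the exocyclic alkene, over-reduction, or mixtures.
 *Fallback (known chemistry):* use stoichiometric Cp2TiCl/collidine (Cuerva–Oltra) on **7** to give the exocyclic 3-hydroxy-cyclogeraniol, then Co(salen)Cl/PhSiH3 HAT isomerization to **8**.
2. **Step 11:** cross-metathesis of a 1,1-disubstituted alkene with a polyene partner may give poor yield or E/Z selectivity, or partner scrambling.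
 *Fallback:* alkylate ethyl acetoacetate with **9** and decarboxylate to the methyl ketone. Then do HWE, DIBAL, and Appel bromination to the allylic bromide. Couple this with the farnesyl phenyl sulfone anion and desulfonylate with Pd/LiBHEt3 (Biellmann squalene-type route).
3. **Step 3:** MeMgBr may over-add to the Weinreb amide or attack it before the ester is consumed.
 *Fallback:* on the methyl ester of **1**, open the lactone with MeLi at −78 °C to the hemiketal and convert it to the ethylene ketal. Esterify, add excess MeMgBr, then hydrolyse the ketal to give **4**.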